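**Retrosynthetic overview**
- The C3–Br of the N–H indole (ring pair A) is installed last by electrophilic bromination. Its pyrrole ring (N1, C2, C3) is disconnected by a Bartoli indolization to a nitro group at C7a. The C7 methoxy group is the required ortho substituent and C3a is the only free ortho C–H.
- The plan rests on one feature of the N-linked indole (ring pair B). C3' ends as a C–Br carbon, and C3a' is an ortho C–H of a para-bromophenyl ring whose bromine becomes C5'–Br. C3' can therefore be carried as C–CO2Me, which stabilises an N,N-diaryl enamine and is later exchanged for bromine by saponification and ipso-bromodecarboxylation.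
- Key disconnection C3'–C3a': a twofold C–H oxidative coupling joins the ester-bearing enamine carbon of an N,N-diaryl β-aminoacrylate to that ortho carbon.
- The acrylate comes from methyl propiolate and a diarylamine. The diarylamine comes from Chan–Lam arylation of 2-bromo-4-methoxy-5-nitroaniline, which is the monobromide of 4-methoxy-3-nitroaniline.
- Ring order: both benzene rings are purchased, the pyrrole ring of B closes first (step 4), and the pyrrole ring of A closes second (step 7).

Key step: step 4

Assumption: the SMILES carries no descriptor for the hindered C4–N1' axis, so axial chirality is not controlled and the product is taken as the racemate if that axis is configurationally stable.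

Step 1
Reactants: 1 4-methoxy-3-nitroaniline
Product: 2 2-bromo-4-methoxy-5-nitroaniline
Conditions: NBS (1.0 equiv), MeCN, 0 °C to rt, dark
Reagents that add atoms: N-bromosuccinimide, O=C1CCC(=O)N1Br
Why: Electrophilic aromatic bromination in which the amino group is the dominant director, its para position is blocked by OMe and the ortho position between NH2 and NO2 is crowded, so bromine should enter the open ortho carbon.

Step 2
Reactants: 2 2-bromo-4-methoxy-5-nitroaniline, 3 4-bromophenylboronic acid
Product: 4 2-bromo-N-(4-bromophenyl)-4-methoxy-5-nitroaniline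
Conditions: 3 (1.5 equiv), Cu(OAc)2 (20 mol %), myristic acid (40 mol %), 2,6-lutidine (1 equiv), toluene, air, rt to 40 °C
Reagents that add atoms: none
Why: Chan–Lam N-arylation, in which the aryl group passes from boron to divalent copper, the aniline binds, air oxidation to trivalent copper triggers C–N reductive elimination, and the absence of any zerovalent metal should leave all C–Br bonds intact while the deactivated diarylamine resists a second arylation.

Step 3
Reactants: 4 2-bromo-N-(4-bromophenyl)-4-methoxy-5-nitroaniline, 5 methyl propiolate
Product: 6 methyl (E)-3-[(4-bromophenyl)(2-bromo-4-methoxy-5-nitrophenyl)amino]prop-2-enoate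
Conditions: 5 (1.5 equiv, slow addition), Cs2CO3 (30 mol %), DMSO, rt
Reagents that add atoms: none
Why: Base-catalysed aza-Michael addition, since the N–H of 4 is acidified by its bromo- and nitroaryl groups to about the level of indole or carbazole, which add to propiolates under carbonate bases, and the tertiary push–pull enamine should settle in the E geometry because no N–H···O=C hydrogen bond can favour the other one.

Step 4
Reactants: 6 methyl (E)-3-[(4-bromophenyl)(2-bromo-4-methoxy-5-nitrophenyl)amino]prop-2-enoate
Product: 9 methyl 5-bromo-1-(2-bromo-4-methoxy-5-nitrophenyl)-1H-indole-3-carboxylate, via vinylpalladium acetate 7 (not isolated), via six-membered palladacycle 8 (not isolated)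
Conditions: Pd(OAc)2 (10 mol %), Cu(OAc)2 (3 equiv), DMA/PivOH 4:1, 90 °C, N2
Reagents that add atoms: none
Why: Pd(OAc)2 attacks the nucleophilic ester-bearing enamine carbon of 6 (the future C3') and loss of its proton gives vinylpalladium acetate 7, in which palladium already lies cis to nitrogen because the E-acrylate carries its C–H on that side. Carboxylate-assisted concerted metalation–deprotonation of an ortho C–H of the 4-bromophenyl ring then gives palladacycle 8, reductive elimination forms C3'–C3a', and Cu(OAc)2 returns zerovalent palladium to the divalent state. The closest known reaction type is the Pd(OAc)2/Cu(OAc)2 oxidative cyclization of N-aryl enaminoesters to indole-3-carboxylates, which also operates on N-substituted enamines made from secondary anilines and alkynoates. The pyrrole ring closes in a formally 5-endo-trig mode with respect to the enamine double bond, realised as ring contraction of the six-membered palladacycle, and no stereocentre is created. The selectivity needed is between the two N-aryl rings and rests on sterics rather than electronics: the bromophenyl ring offers two equivalent open ortho C–H bonds, whereas the single ortho C–H of the other ring is wedged between N and NO2, that ring is twisted out of the enamine plane by its ortho bromine, and closure there would press NO2 against the ester and Br against the remaining N-aryl group. The moderate temperature, the absence of phosphine and the excess of Cu(OAc)2 are chosen to keep the lifetime of zerovalent palladium too short for insertion into the C–Br bonds.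

Step 5
Reactants: 9 methyl 5-bromo-1-(2-bromo-4-methoxy-5-nitrophenyl)-1H-indole-3-carboxylate
Product: 11 5-bromo-1-(2-bromo-4-methoxy-5-nitrophenyl)-1H-indole-3-carboxylic acid, via lithium carboxylate 10 (not isolated)
Conditions: LiOH·H2O (4 equiv), THF/H2O 3:1, 45 °C; then 1 M HCl to pH 2
Reagents that add atoms: lithium hydroxide, [Li+].[OH-]
Why: Ester saponification by acyl–oxygen cleavage, run without methanol and at mild temperature because displacement of the bromine para to NO2 or of the methoxy group ortho to NO2 by hydroxide on a mononitroarene needs far harsher conditions.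

Step 6
Reactants: 11 5-bromo-1-(2-bromo-4-methoxy-5-nitrophenyl)-1H-indole-3-carboxylic acid
Product: 12 3,5-dibromo-1-(2-bromo-4-methoxy-5-nitrophenyl)-1H-indole
Conditions: NBS (1.05 equiv), DMF, 0 °C to rt, dark
Reagents that add atoms: N-bromosuccinimide, O=C1CCC(=O)N1Br
Why: Hunsdiecker-type ipso-bromodecarboxylation of an electron-rich heteroaromatic acid, in which electrophilic bromine adds at C3', the most nucleophilic carbon present, rearomatization occurs by loss of CO2 instead of a proton, and the single equivalent of NBS limits attack at C2'.

Step 7
Reactants: 12 3,5-dibromo-1-(2-bromo-4-methoxy-5-nitrophenyl)-1H-indole, 13 vinylmagnesium bromide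
Product: 16 5-bromo-4-(3,5-dibromo-1H-indol-1-yl)-7-methoxy-1H-indole, via nitrosoarene 14 (not isolated), via O-vinylhydroxylamine magnesium salt 15 (not isolated)
Conditions: 13 (3.5 equiv, 1 M in THF), THF, −40 °C; then sat. aq. NH4Cl
Reagents that add atoms: none
Why: Bartoli indole synthesis, in which the first equivalent of 13 attacks a nitro oxygen and collapses to nitrosoarene 14, the second gives 15 whose [3,3]-sigmatropic shift is steered by the flanking OMe group to the only free ortho carbon and forms C3–C3a, ring closure, deprotonation by the third equivalent and loss of water on work-up complete the pyrrole ring, and at −40 °C this Grignard reagent should not exchange with the aryl or indolyl bromides.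

Step 8
Reactants: 16 5-bromo-4-(3,5-dibromo-1H-indol-1-yl)-7-methoxy-1H-indole
Product: 17 rivularin B, 3,5-dibromo-4-(3,5-dibromo-1H-indol-1-yl)-7-methoxy-1H-indole
Conditions: NBS (1.0 equiv), DMF, −20 to 0 °C, dark
Reagents that add atoms: N-bromosuccinimide, O=C1CCC(=O)N1Br
Why: Electrophilic bromination of an N–H indole at C3, its intrinsically most nucleophilic carbon, while the N-linked indole is already blocked at C3' and deactivated and C6 is shielded between Br and OMe.

**Compound list**
1 | 4-methoxy-3-nitroaniline | COc1ccc(N)cc1[N+](=O)[O-] | starting material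
2 | 2-bromo-4-methoxy-5-nitroaniline | COc1cc(Br)c(N)cc1[N+](=O)[O-] | intermediate
3 | 4-bromophenylboronic acid | OB(O)c1ccc(Br)cc1 | starting material
4 | 2-bromo-N-(4-bromophenyl)-4-methoxy-5-nitroaniline | COc1cc(Br)c(Nc2ccc(Br)cc2)cc1[N+](=O)[O-] | intermediate
5 | methyl propiolate | C#CC(=O)OC | starting material
6 | methyl (E)-3-[(4-bromophenyl)(2-bromo-4-methoxy-5-nitrophenyl)amino]prop-2-enoate | COC(=O)/C=C/N(c1ccc(Br)cc1)c1cc([N+](=O)[O-])c(OC)cc1Br | intermediate
7 | vinylpalladium acetate, methyl (Z)-2-(acetoxypalladio)-3-[(4-bromophenyl)(2-bromo-4-methoxy-5-nitrophenyl)amino]prop-2-enoate, neutral ligands omitted, forms in the flask | COC(=O)/C([Pd]OC(C)=O)=C/N(c1ccc(Br)cc1)c1cc([N+](=O)[O-])c(OC)cc1Br | intermediate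
8 | six-membered palladacycle with Pd bridging C3' and C3a', neutral ligands omitted, forms in the flask | COC(=O)C1=CN(c2cc([N+](=O)[O-])c(OC)cc2Br)c2ccc(Br)cc2[Pd]1 | intermediate
9 | methyl 5-bromo-1-(2-bromo-4-methoxy-5-nitrophenyl)-1H-indole-3-carboxylate | COC(=O)c1cn(-c2cc([N+](=O)[O-])c(OC)cc2Br)c2ccc(Br)cc12 | intermediate
10 | lithium 5-bromo-1-(2-bromo-4-methoxy-5-nitrophenyl)-1H-indole-3-carboxylate, forms in the flask | [Li+].[O-]C(=O)c1cn(-c2cc([N+](=O)[O-])c(OC)cc2Br)c2ccc(Br)cc12 | intermediate
11 | 5-bromo-1-(2-bromo-4-methoxy-5-nitrophenyl)-1H-indole-3-carboxylic acid | OC(=O)c1cn(-c2cc([N+](=O)[O-])c(OC)cc2Br)c2ccc(Br)cc12 | intermediate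
12 | 3,5-dibromo-1-(2-bromo-4-methoxy-5-nitrophenyl)-1H-indole | COc1cc(Br)c(-n2cc(Br)c3cc(Br)ccc32)cc1[N+](=O)[O-] | intermediate
13 | vinylmagnesium bromide | C=C[Mg]Br | starting material
14 | 3,5-dibromo-1-(2-bromo-4-methoxy-5-nitrosophenyl)-1H-indole, forms in the flask | COc1cc(Br)c(-n2cc(Br)c3cc(Br)ccc32)cc1N=O | intermediate
15 | bromomagnesium N-[4-bromo-5-(3,5-dibromo-1H-indol-1-yl)-2-methoxyphenyl]-N-(vinyloxy)amide, forms in the flask | COc1cc(Br)c(-n2cc(Br)c3cc(Br)ccc32)cc1N([Mg]Br)OC=C | intermediate
16 | 5-bromo-4-(3,5-dibromo-1H-indol-1-yl)-7-methoxy-1H-indole | COc1cc(Br)c(-n2cc(Br)c3cc(Br)ccc32)c2cc[nH]c12 | intermediate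
17 | rivularin B, 3,5-dibromo-4-(3,5-dibromo-1H-indol-1-yl)-7-methoxy-1H-indole | COc1cc(Br)c(-n2cc(Br)c3cc(Br)ccc32)c2c(Br)c[nH]c12 | target

Total step count: 8. Longest linear sequence: 8 steps (1 to 17).

**Steps most likely to fail**

Step 4.
- Palladation may be slow, because the nitrogen lone pair that feeds the enamine carbon is shared with two aryl rings.
- Transient zerovalent palladium may insert into the nitro-activated C–Br bond ortho to nitrogen, and a Heck-type closure onto the wrong ring could follow.
- PhI(OAc)2 is not relied on as oxidant. A tertiary enamine cannot pass through an imine tautomer, so acetoxylation of the enamine carbon would compete.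
- The fallback sets out from 6. The enamine carbon would first be iodinated with N-iodosuccinimide (O=C1CCC(=O)N1I; MeCN, 0 °C to rt) to give methyl (Z)-3-[(4-bromophenyl)(2-bromo-4-methoxy-5-nitrophenyl)amino]-2-iodoprop-2-enoate F1.
- Its C–I bond is far more reactive toward zerovalent palladium than any C–Br bond. It would then be used in a redox-neutral intramolecular C–H alkenylation (Pd(PPh3)4, K2CO3, PivOH 30 mol %, DMA, 80 °C).
- This reaches palladacycle 8 by oxidative addition instead of electrophilic palladation and returns to the route at 9.

Step 7.
- The Grignard reagent may add to ring carbons of the nitroarene.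
- The nitro group may be reduced only to the aniline level.
- The [3,3] shift toward a carbon next to the bulky N-indolyl group may be slow.
- The fallback sets out from 12 and builds the pyrrole ring from an alkyne. Fe powder and NH4Cl (EtOH/H2O, 70 °C) should give 4-bromo-5-(3,5-dibromo-1H-indol-1-yl)-2-methoxyaniline F2.
- N-Iodosuccinimide (MeCN, catalytic TFA, 0 °C) should iodinate the only free position ortho to NH2, giving 4-bromo-3-(3,5-dibromo-1H-indol-1-yl)-2-iodo-6-methoxyaniline F3.
- Sonogashira coupling with ethynyltrimethylsilane (C#C[Si](C)(C)C; PdCl2(PPh3)2, CuI, Et3N, rt), selective for C–I, should give 4-bromo-3-(3,5-dibromo-1H-indol-1-yl)-6-methoxy-2-[(trimethylsilyl)ethynyl]aniline F4.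
- K2CO3 in MeOH should unmask 4-bromo-3-(3,5-dibromo-1H-indol-1-yl)-2-ethynyl-6-methoxyaniline F5.
- A 5-endo-dig hydroamination with CuI (DMF, 100 °C) returns to the route at 16.

Step 3.
- N–C bond formation may be sluggish because the nitrogen is hindered and weakly nucleophilic.
- The base may oligomerize the propiolate.
- The fallback sets out from 4 and replaces the basic conjugate addition with an acid-catalysed condensation. The reagent is methyl 3,3-dimethoxypropanoate (COC(=O)CC(OC)OC), the acetal of methyl formylacetate, with camphorsulfonic acid (10 mol %) in refluxing toluene and continuous removal of methanol.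
- The oxocarbenium ion formed from the acetal is electrophilic enough to capture a weakly nucleophilic diarylamine. This mirrors the known condensation of diarylamines with enolizable aldehydes to N,N-diaryl enamines.
- No compound outside the list is made (F0), and the sequence returns to the route at 6.

**Further compounds**
F1 | step 4 | methyl (Z)-3-[(4-bromophenyl)(2-bromo-4-methoxy-5-nitrophenyl)amino]-2-iodoprop-2-enoate | COC(=O)/C(I)=C/N(c1ccc(Br)cc1)c1cc([N+](=O)[O-])c(OC)cc1Br
F2 | step 7 | 4-bromo-5-(3,5-dibromo-1H-indol-1-yl)-2-methoxyaniline | COc1cc(Br)c(-n2cc(Br)c3cc(Br)ccc32)cc1N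
F3 | step 7 | 4-bromo-3-(3,5-dibromo-1H-indol-1-yl)-2-iodo-6-methoxyaniline | COc1cc(Br)c(-n2cc(Br)c3cc(Br)ccc32)c(I)c1N
F4 | step 7 | 4-bromo-3-(3,5-dibromo-1H-indol-1-yl)-6-methoxy-2-[(trimethylsilyl)ethynyl]aniline | COc1cc(Br)c(-n2cc(Br)c3cc(Br)ccc32)c(C#C[Si](C)(C)C)c1N
F5 | step 7 | 4-bromo-3-(3,5-dibromo-1H-indol-1-yl)-2-ethynyl-6-methoxyaniline | COc1cc(Br)c(-n2cc(Br)c3cc(Br)ccc32)c(C#C)c1N
F0 | step 3 | none | none
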